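**Retrosynthetic overview**

1. The strategy rests on C10: it is a ring A carbon allylic to C11=C12 and also the ring B neighbour of the C9 carbinol. The ten-membered ring B (C1–C10) is therefore closed last at C9–C10, by γ-attack of a ring A allylchromium (metal on C12) on a tethered C9 aldehyde; C9 acetylation and C8 desilylation finish.
2. The cyclization precursor is cut at C4–C5 (Negishi coupling, Z C5=C6 retained) into a ring A alkyl iodide (C1–C4, C10–C14) and a Z-iodoalkenyl γ-lactone (C5–C9, C17–C19).
3. Ring A comes from (S)-carvone (its C=O becomes C10, its CH2 C1, its isopropenyl carbon C14): anti boron aldol with a C2–C4 aldehyde, methylation anti to isopropenyl, then Criegee degradation to the C14 acetate. This is done before any C5=C6 olefin exists, because ozone would cleave it.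
4. The lactone comes from dimethyl (S)-malate: Fráter–Seebach methylation (C17), Seebach dioxolanone alkylation (C8 with C9), propynyl addition and asymmetric transfer hydrogenation (C7), hydroalumination–iodination, oxidative lactonization.
5. Ring order: ring A (from carvone), then the γ-lactone, then ring B (step 24).

Key step: step 24

Remark: briarane numbering (C1–C20) is used for all intermediates; 33, 34 and 37 are handled as mixtures at C10/C12, centres that step 24 erases; aldehyde 18 and 1-propynyllithium are taken as purchased.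

**Lactone fragment (steps 1–11)**

Step 1
Reactants: 1 dimethyl (S)-malate
Product: 3 dimethyl (2S,3R)-2-hydroxy-3-methylbutanedioate, via dilithium alkoxide enolate 2 (not isolated)
Conditions: LiN(SiMe3)2 (2.2 equiv), THF, −78 °C; MeI, −78 → −20 °C; aq NH4Cl
Reagents that add atoms: iodomethane, CI
Why: Fráter–Seebach alkylation, in which the chelated dilithium alkoxide enolate is methylated on the face anti to the C2 alkoxide, setting the 3R centre (C17).

Step 2
Reactants: 3 dimethyl (2S,3R)-2-hydroxy-3-methylbutanedioate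
Product: 4 (2S,3R)-2-hydroxy-3-methylbutanedioic acid
Conditions: KOH, H2O/MeOH, 0 °C → rt; HCl to pH 1
Reagents that add atoms: potassium hydroxide, [K+].[OH-]
Why: Ester saponification; the dicarboxylate is not enolized under these conditions, so C17 should be kept.

Step 3
Reactants: 4 (2S,3R)-2-hydroxy-3-methylbutanedioic acid
Product: 5 (2R)-2-[(2S,4S)-2-tert-butyl-5-oxo-1,3-dioxolan-4-yl]propanoic acid
Conditions: pivalaldehyde, TsOH (cat.), H2SO4 (cat.), pentane, reflux (Dean–Stark); recrystallization
Reagents that add atoms: pivalaldehyde, CC(C)(C)C=O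
Why: Seebach acetalization of the α-hydroxy acid unit, in which the five-membered cis dioxolanone is the thermodynamic product and the new acetal centre stores the C2 configuration.

Step 4
Reactants: 5 (2R)-2-[(2S,4S)-2-tert-butyl-5-oxo-1,3-dioxolan-4-yl]propanoic acid
Product: 7 (2R)-2-[(2S,4R)-4-(benzyloxymethyl)-2-tert-butyl-5-oxo-1,3-dioxolan-4-yl]propanoic acid, via dilithium carboxylate enolate 6 (not isolated)
Conditions: LiN(SiMe3)2 (2.2 equiv), THF, −78 °C; BnOCH2Cl, −78 → −30 °C; aq HCl
Reagents that add atoms: benzyl chloromethyl ether, ClCOCc1ccccc1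
Why: Seebach self-regeneration of stereocentres, in which the enolate is alkylated anti to the tert-butyl group so that C9 takes the place of the former hydrogen and C8 is set with net retention.

Step 5
Reactants: 7 (2R)-2-[(2S,4R)-4-(benzyloxymethyl)-2-tert-butyl-5-oxo-1,3-dioxolan-4-yl]propanoic acid
Product: 9 (3R,4S)-3-(benzyloxymethyl)-3-hydroxy-4-methyloxolan-2-one, via hydroxy dioxolanone 8 (not isolated)
Conditions: BH3·SMe2, THF, 0 °C → rt; MeOH; then TsOH·H2O (cat.), CH2Cl2, rt
Reagents that add atoms: none
Why: Borane reduces the carboxylic acid chemoselectively beside the dioxolanone, and acid-catalysed translactonization of 8 then releases pivalaldehyde and the tertiary C8 hydroxyl without touching a stereocentre.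

Step 6
Reactants: 9 (3R,4S)-3-(benzyloxymethyl)-3-hydroxy-4-methyloxolan-2-one
Product: 10 (3R,4S)-3-hydroxy-3-(hydroxymethyl)-4-methyloxolan-2-one
Conditions: H2 (1 atm), Pd/C (10 %), EtOAc, rt
Reagents that add atoms: none
Why: Hydrogenolysis of the benzyl ether, placed here because no C–C multiple bond or iodide is yet present.

Step 7
Reactants: 10 (3R,4S)-3-hydroxy-3-(hydroxymethyl)-4-methyloxolan-2-one
Product: 11 (3R,4S)-4-methyl-3-(triethylsilyloxy)-3-(triethylsilyloxymethyl)oxolan-2-one
Conditions: Et3SiOTf (3 equiv), 2,6-lutidine, CH2Cl2, −78 → 0 °C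
Reagents that add atoms: triethylsilyl triflate, CC[Si](CC)(CC)OS(=O)(=O)C(F)(F)F
Why: Silylation with a silyl triflate, which is reactive enough for the tertiary C8 hydroxyl; C8 has no hydrogen, so no ketene acetal can form.

Step 8
Reactants: 11 (3R,4S)-4-methyl-3-(triethylsilyloxy)-3-(triethylsilyloxymethyl)oxolan-2-one
Product: 12 7-hydroxy-6-methyl-5-(triethylsilyloxy)-5-(triethylsilyloxymethyl)hept-2-yn-4-one
Conditions: LiC≡CCH3 (1.3 equiv), THF, −78 → −40 °C; aq NH4Cl
Reagents that add atoms: 1-propynyllithium, [Li]C#CC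
Why: Alkynyllithium addition to a lactone, which should stop at the ketone stage because the lithium hemiketal persists at low temperature.

Step 9
Reactants: 12 7-hydroxy-6-methyl-5-(triethylsilyloxy)-5-(triethylsilyloxymethyl)hept-2-yn-4-one
Product: 13 (4S)-2-methyl-3-(triethylsilyloxy)-3-(triethylsilyloxymethyl)hept-5-yne-1,4-diol
Conditions: Ru[(R,R)-TsDPEN](p-cymene) (2 mol %), iPrOH, rt
Reagents that add atoms: none
Why: Noyori asymmetric transfer hydrogenation of an ynone, in which the (R,R) catalyst, with the alkyne as directing π-group, should deliver hydride under reagent control to give the C7 carbinol of the target (7S).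

Step 10
Reactants: 13 (4S)-2-methyl-3-(triethylsilyloxy)-3-(triethylsilyloxymethyl)hept-5-yne-1,4-diol
Product: 15 (Z)-6-iodo-2-methyl-3-(triethylsilyloxy)-3-(triethylsilyloxymethyl)hept-5-ene-1,4-diol, via cyclic alkenylaluminate 14 (not isolated)
Conditions: NaAlH2(OCH2CH2OCH3)2 (Red-Al, 4 equiv), THF, 0 °C → rt; EtOAc; then I2, THF, −78 → 0 °C; aq Na2S2O3/Rochelle salt
Reagents that add atoms: iodine, II
Why: Hydroxyl-directed trans-hydroalumination of the propargylic alcohol places aluminium on the distal carbon C5 in a five-membered aluminate, and iodinolysis with retention gives the Z iodide (iodine cis to C7).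

Step 11
Reactants: 15 (Z)-6-iodo-2-methyl-3-(triethylsilyloxy)-3-(triethylsilyloxymethyl)hept-5-ene-1,4-diol
Product: 16 Z-iodoalkenyl lactone, 5-[(Z)-2-iodoprop-1-enyl]-3-methyl-4-(triethylsilyloxy)-4-(triethylsilyloxymethyl)oxolan-2-one (methyl, silyloxy and alkenyl all cis)
Conditions: TEMPO (20 mol %), PhI(OAc)2 (3 equiv), CH2Cl2, rt
Reagents that add atoms: none
Why: TEMPO/PhI(OAc)2 oxidative lactonization of a 1,4-diol, in which the primary alcohol is oxidized first and the lactol formed with the hindered C7 hydroxyl is oxidized on to the γ-lactone.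

**Ring A fragment (steps 12–18)**

Step 12
Reactants: 17 (S)-carvone; 18 3-(tert-butyldimethylsilyloxy)propanal
Product: 21 (5S,6S)-6-[(1S)-3-(tert-butyldimethylsilyloxy)-1-hydroxypropyl]-2-methyl-5-(prop-1-en-2-yl)cyclohex-2-en-1-one, via boron enolate 19 (not isolated), via boron aldolate 20 (not isolated)
Conditions: (c-C6H11)2BCl, Et3N, Et2O, −78 → 0 °C; 18, −78 → −20 °C; then H2O2, MeOH, pH 7 buffer, 0 °C
Reagents that add atoms: none
Why: Boron-mediated aldol addition (Brown dicyclohexylboron enolate), in which the cyclic enolate necessarily has E geometry and should react through a Zimmerman–Traxler chair on the face anti to isopropenyl, giving the anti aldol with the 2S carbinol and the side chain trans to isopropenyl at C1.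

Step 13
Reactants: 21 the aldol
Product: 22 triethylsilyl ether of 21
Conditions: Et3SiOTf, 2,6-lutidine, CH2Cl2, −78 °C
Reagents that add atoms: triethylsilyl triflate, CC[Si](CC)(CC)OS(=O)(=O)C(F)(F)F
Why: Silyl ether formation, which masks the aldol hydroxyl against retro-aldol cleavage in the next step.

Step 14
Reactants: 22 triethylsilyl ether of 21
Product: 24 6-methylated ketone (C1 quaternary; methyl trans and C2 chain cis to isopropenyl), via lithium enolate 23 (not isolated)
Conditions: LiN(iPr)2, THF, −78 °C; MeI, DMPU, −78 → −20 °C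
Reagents that add atoms: iodomethane, CI
Why: Kinetic α′-deprotonation and enolate alkylation, in which iodomethane should enter anti to the isopropenyl group and so make C1 quaternary with C15 trans and the C2 chain cis to the C14 substituent.

Step 15
Reactants: 24 6-methylated ketone
Product: 27 C14 acetate (isopropenyl replaced by acetoxy with retention), via methoxy hydroperoxide 25 (not isolated), via peracetate 26 (not isolated)
Conditions: O3, CH2Cl2/MeOH (4:1), −78 °C (Sudan Red 7B end point); then Ac2O, Et3N, DMAP (cat.), 0 °C → rt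
Reagents that add atoms: ozone, [O-][O+]=O; methanol, CO
Why: Ozonolysis of the electron-rich isopropenyl group in methanol followed by Criegee rearrangement of the peracetate, in which C14 migrates to oxygen with retention and acetate demethylates the dioxycarbenium ion to leave the C14 acetate, while the electron-poor enone is untouched.

Step 16
Reactants: 27 C14 acetate
Product: 28 diol (C2 and C4 hydroxyls free)
Conditions: HF·pyridine, THF, 0 °C → rt
Reagents that add atoms: none
Why: Acidic, non-basic desilylation of both silyl ethers; a possible 1,3-acetyl shift between O14 and O2 is of no consequence because both oxygens end as acetates.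

Step 17
Reactants: 28 diol
Product: 29 C4 iodide with free C2 hydroxyl
Conditions: I2, PPh3, imidazole, CH2Cl2, 0 °C
Reagents that add atoms: iodine, II
Why: Appel-type iodination (Garegg conditions), selective for the primary alcohol over the neopentyl secondary C2 hydroxyl.

Step 18
Reactants: 29 C4 iodide with free C2 hydroxyl
Product: 30 ring A iodide, 5-acetoxy-6-[(1S)-1-acetoxy-3-iodopropyl]-2,6-dimethylcyclohex-2-en-1-one (carvone numbering)
Conditions: Ac2O, DMAP, Et3N, CH2Cl2, rt
Reagents that add atoms: acetic anhydride, CC(=O)OC(C)=O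
Why: DMAP-catalysed acetylation of the remaining hydroxyl gives the C2, C14 diacetate.

**Union and ring B (steps 19–26)**

Step 19
Reactants: 30 ring A iodide; 16 Z-iodoalkenyl lactone
Product: 32 coupled enone (C4–C5 bond, Z C5=C6), via alkylzinc iodide 31 (not isolated)
Conditions: Zn dust (activated with BrCH2CH2Br and Me3SiCl), DMA, 40 °C; then 16, Pd(PPh3)4 (5 mol %), THF, rt → 45 °C
Reagents that add atoms: none
Why: Zinc insertion into the primary iodide and Negishi sp3–sp2 coupling under zerovalent palladium catalysis, in which the alkenyl iodide reacts with retention and so fixes the Z C5=C6 olefin, while enone, acetates and lactone tolerate the alkylzinc.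

Step 20
Reactants: 32 coupled enone
Product: 33 C10 allylic alcohol (epimers at C10)
Conditions: NaBH4, CeCl3·7H2O, MeOH, −78 → −40 °C; AcOH quench
Reagents that add atoms: none
Why: Luche 1,2-reduction of the enone; the new C10 carbinol centre need not be controlled because it is erased in steps 21 and 24.

Step 21
Reactants: 33 C10 allylic alcohol
Product: 34 C12 allylic bromide with C10=C11 (drawn as one C12 epimer; its epimer and the C10 bromide accompany it)
Conditions: CBr4, PPh3, 2,6-lutidine, CH2Cl2, −20 → 0 °C
Reagents that add atoms: carbon tetrabromide, BrC(Br)(Br)Br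
Why: Appel bromination of the neopentyl allylic alcohol, expected to proceed with allylic transposition (SN2′) to the less hindered C12 bromide; all regio- and stereoisomers are usable in step 24.

Step 22
Reactants: 34 C12 allylic bromide
Product: 35 C9 primary alcohol (C8 triethylsilyl ether kept)
Conditions: HF·pyridine, THF, −10 → 0 °C (no added pyridine)
Reagents that add atoms: none
Why: Selective acidic cleavage of the primary triethylsilyl ether beside the tertiary one on steric grounds, in a medium without free nucleophilic amine for the allylic bromide.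

Step 23
Reactants: 35 C9 primary alcohol
Product: 36 C9 aldehyde, the cyclization precursor
Conditions: Dess–Martin periodinane, NaHCO3, CH2Cl2, 0 °C → rt
Reagents that add atoms: none
Why: Dess–Martin oxidation under buffered, non-basic conditions; the aldehyde has no α-hydrogen and the bromide is inert.

Step 24
Reactants: 36 C9 aldehyde
Product: 38 tricyclic C9 alcohol with C8 triethylsilyl ether, via allylchromium dichloride 37 (not isolated)
Conditions: CrCl2 (8 equiv), THF, rt, slow addition of 36 (final 2 mM); H2O
Reagents that add atoms: none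
Why: Two equivalents of CrCl2 reduce the C–Br bond by two single-electron transfers to the trivalent allylchromium 37, whose metal shifts freely between C10 and C12 and between the two ring faces, so every bromide isomer in 36 gives the same nucleophile with chromium on the secondary C12 rather than the neopentyl C10. This species adds through its γ-carbon C10 to the C9 aldehyde in a closed six-membered chair (Cr–C12–C11=C10···C9=O), the closest known reaction being the intramolecular Nozaki–Hiyama–Kishi allylation used for medium-ring closure; C9–C10 is the only new bond and the olefin returns to C11=C12. Ring B is closed as a ten-membered carbocycle in the 10-exo-trig mode at the aldehyde carbon. C10 is set by the ring A substituents: chromium on the face of the C14 acetate would be syn-axial to it, so the metal sits on the face of the C15 methyl and hands C9 over suprafacially to that face of C10, anti to the C1–C2 bond (trans ring fusion). C9 is set by the chair, in which the cyclic allyl unit is Z-configured (C1 axial) and C8 lies equatorial, giving the 9,10-syn relationship of the target. The step needs γ- over α-attack and cyclization over oligomerization, secured by the position of chromium and by slow addition at high dilution, while acetates, lactone, silyl ether and the C5=C6 olefin are inert to divalent chromium.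

Step 25
Reactants: 38 tricyclic C9 alcohol
Product: 39 C9 acetate with C8 triethylsilyl ether
Conditions: Ac2O, DMAP, pyridine, rt → 40 °C
Reagents that add atoms: acetic anhydride, CC(=O)OC(C)=O
Why: DMAP-catalysed acetylation of the hindered secondary C9 alcohol; the tertiary C8 oxygen stays silylated.

Step 26
Reactants: 39 C9 acetate
Product: 40 CNP0187165.2
Conditions: HF·pyridine, pyridine, THF, 0 °C → rt
Reagents that add atoms: none
Why: HF·pyridine cleavage of the tertiary silyl ether under non-basic conditions that avoid acetyl migration from O9 to O8.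

**Compound list**

1 | dimethyl (S)-malate | COC(=O)C[C@H](O)C(=O)OC | starting material
2 | dilithium alkoxide enolate of 1 | COC(O[Li])=C[C@H](O[Li])C(=O)OC | intermediate
3 | dimethyl (2S,3R)-2-hydroxy-3-methylbutanedioate | COC(=O)[C@H](C)[C@H](O)C(=O)OC | intermediate
4 | (2S,3R)-2-hydroxy-3-methylbutanedioic acid | OC(=O)[C@H](C)[C@H](O)C(O)=O | intermediate
5 | (2R)-2-[(2S,4S)-2-tert-butyl-5-oxo-1,3-dioxolan-4-yl]propanoic acid (tert-butyl cis to side chain) | CC(C)(C)[C@@H]1OC(=O)[C@@H](O1)[C@@H](C)C(O)=O | intermediate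
6 | dilithium carboxylate enolate of 5 | CC(C)(C)[C@@H]1OC(O[Li])=C(O1)[C@@H](C)C(=O)O[Li] | intermediate
7 | (2R)-2-[(2S,4R)-4-(benzyloxymethyl)-2-tert-butyl-5-oxo-1,3-dioxolan-4-yl]propanoic acid (benzyloxymethyl trans to tert-butyl) | CC(C)(C)[C@@H]1OC(=O)[C@@](COCc2ccccc2)(O1)[C@@H](C)C(O)=O | intermediate
8 | hydroxy dioxolanone (CO2H of 7 reduced to CH2OH) | CC(C)(C)[C@@H]1OC(=O)[C@@](COCc2ccccc2)(O1)[C@@H](C)CO | intermediate
9 | (3R,4S)-3-(benzyloxymethyl)-3-hydroxy-4-methyloxolan-2-one (OH cis to methyl; C=O is C7, ring CH2 is C19) | O=C1OC[C@H](C)[C@@]1(O)COCc1ccccc1 | intermediate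
10 | (3R,4S)-3-hydroxy-3-(hydroxymethyl)-4-methyloxolan-2-one | O=C1OC[C@H](C)[C@@]1(O)CO | intermediate
11 | (3R,4S)-4-methyl-3-(triethylsilyloxy)-3-(triethylsilyloxymethyl)oxolan-2-one | O=C1OC[C@H](C)[C@@]1(O[Si](CC)(CC)CC)CO[Si](CC)(CC)CC | intermediate
12 | 7-hydroxy-6-methyl-5-(triethylsilyloxy)-5-(triethylsilyloxymethyl)hept-2-yn-4-one (C8, C17 as in 11) | CC#CC(=O)[C@](O[Si](CC)(CC)CC)(CO[Si](CC)(CC)CC)[C@@H](C)CO | intermediate
13 | (4S)-2-methyl-3-(triethylsilyloxy)-3-(triethylsilyloxymethyl)hept-5-yne-1,4-diol | CC#C[C@H](O)[C@](O[Si](CC)(CC)CC)(CO[Si](CC)(CC)CC)[C@@H](C)CO | intermediate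
14 | sodium alkenylaluminate, five-membered ring O7–Al–C5=C6–C7 (simplified) | [Na+].CC1=C[C@H](O[Al-]1(OCCOC)OCCOC)[C@](O[Si](CC)(CC)CC)(CO[Si](CC)(CC)CC)[C@@H](C)CO | intermediate
15 | (Z)-6-iodo-2-methyl-3-(triethylsilyloxy)-3-(triethylsilyloxymethyl)hept-5-ene-1,4-diol | C/C(I)=C/[C@H](O)[C@](O[Si](CC)(CC)CC)(CO[Si](CC)(CC)CC)[C@@H](C)CO | intermediate
16 | Z-iodoalkenyl lactone (C5–C9, C17–C19; methyl, silyloxy and alkenyl all cis) | CC[Si](CC)(CC)OC[C@@]1(O[Si](CC)(CC)CC)[C@H](/C=C(/C)I)OC(=O)[C@@H]1C | intermediate
17 | (S)-carvone | CC1=CC[C@@H](CC1=O)C(C)=C | starting material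
18 | 3-(tert-butyldimethylsilyloxy)propanal | O=CCCO[Si](C)(C)C(C)(C)C | starting material
19 | dicyclohexylboron enolate of 17 (C1=C10) | CC1=CC[C@H](C(C)=C)C=C1OB(C1CCCCC1)C1CCCCC1 | intermediate
20 | dicyclohexylboron aldolate | CC1=CC[C@H](C(C)=C)[C@@H]([C@@H](OB(C2CCCCC2)C2CCCCC2)CCO[Si](C)(C)C(C)(C)C)C1=O | intermediate
21 | (5S,6S)-6-[(1S)-3-(tert-butyldimethylsilyloxy)-1-hydroxypropyl]-2-methyl-5-(prop-1-en-2-yl)cyclohex-2-en-1-one | CC1=CC[C@H](C(C)=C)[C@@H]([C@@H](O)CCO[Si](C)(C)C(C)(C)C)C1=O | intermediate
22 | triethylsilyl ether of 21 | CC1=CC[C@H](C(C)=C)[C@@H]([C@@H](O[Si](CC)(CC)CC)CCO[Si](C)(C)C(C)(C)C)C1=O | intermediate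
23 | lithium enolate of 22 (C1=C10) | CC1=CC[C@H](C(C)=C)C([C@@H](O[Si](CC)(CC)CC)CCO[Si](C)(C)C(C)(C)C)=C1O[Li] | intermediate
24 | 6-methylated ketone (methyl trans, C2 chain cis to isopropenyl) | CC1=CC[C@H](C(C)=C)[C@](C)([C@@H](O[Si](CC)(CC)CC)CCO[Si](C)(C)C(C)(C)C)C1=O | intermediate
25 | α-methoxy hydroperoxide (mixture at the peroxy carbon) | CC1=CC[C@H](C(C)(OC)OO)[C@](C)([C@@H](O[Si](CC)(CC)CC)CCO[Si](C)(C)C(C)(C)C)C1=O | intermediate
26 | peracetate of 25 | CC1=CC[C@H](C(C)(OC)OOC(C)=O)[C@](C)([C@@H](O[Si](CC)(CC)CC)CCO[Si](C)(C)C(C)(C)C)C1=O | intermediate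
27 | C14 acetate, bis-silyl ether | CC1=CC[C@H](OC(C)=O)[C@](C)([C@@H](O[Si](CC)(CC)CC)CCO[Si](C)(C)C(C)(C)C)C1=O | intermediate
28 | C2, C4 diol | CC1=CC[C@H](OC(C)=O)[C@](C)([C@@H](O)CCO)C1=O | intermediate
29 | C4 iodide, C2 alcohol | CC1=CC[C@H](OC(C)=O)[C@](C)([C@@H](O)CCI)C1=O | intermediate
30 | ring A iodide, C2 and C14 diacetate | CC1=CC[C@H](OC(C)=O)[C@](C)([C@@H](OC(C)=O)CCI)C1=O | intermediate
31 | alkylzinc iodide from 30 | CC1=CC[C@H](OC(C)=O)[C@](C)([C@@H](OC(C)=O)CC[Zn]I)C1=O | intermediate
32 | coupled enone (C10 ketone, Z C5=C6, lactone with C8 and C9 triethylsilyl ethers) | CC1=CC[C@H](OC(C)=O)[C@](C)([C@@H](OC(C)=O)CC/C(C)=C\[C@@H]2OC(=O)[C@H](C)[C@@]2(O[Si](CC)(CC)CC)CO[Si](CC)(CC)CC)C1=O | intermediate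
33 | C10 allylic alcohol (C10 epimers) | CC1=CC[C@H](OC(C)=O)[C@](C)([C@@H](OC(C)=O)CC/C(C)=C\[C@@H]2OC(=O)[C@H](C)[C@@]2(O[Si](CC)(CC)CC)CO[Si](CC)(CC)CC)C1O | intermediate
34 | C12 allylic bromide, C10=C11 (one epimer drawn) | Br[C@@H]1C[C@H](OC(C)=O)[C@@](C)(C=C1C)[C@@H](OC(C)=O)CC/C(C)=C\[C@@H]2OC(=O)[C@H](C)[C@@]2(O[Si](CC)(CC)CC)CO[Si](CC)(CC)CC | intermediate
35 | C9 primary alcohol of 34 | Br[C@@H]1C[C@H](OC(C)=O)[C@@](C)(C=C1C)[C@@H](OC(C)=O)CC/C(C)=C\[C@@H]2OC(=O)[C@H](C)[C@@]2(O[Si](CC)(CC)CC)CO | intermediate
36 | C9 aldehyde, cyclization precursor | Br[C@@H]1C[C@H](OC(C)=O)[C@@](C)(C=C1C)[C@@H](OC(C)=O)CC/C(C)=C\[C@@H]2OC(=O)[C@H](C)[C@@]2(O[Si](CC)(CC)CC)C=O | intermediate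
37 | allylchromium dichloride, chromium on C12 (equilibrating, solvent ligands omitted) | Cl[Cr](Cl)C1C[C@H](OC(C)=O)[C@@](C)(C=C1C)[C@@H](OC(C)=O)CC/C(C)=C\[C@@H]2OC(=O)[C@H](C)[C@@]2(O[Si](CC)(CC)CC)C=O | intermediate
38 | tricyclic C9 alcohol, C8 triethylsilyl ether | CC(=O)O[C@H]1CC=C(C)[C@@H]2[C@H](O)[C@@]3(O[Si](CC)(CC)CC)[C@H](/C=C(/C)CC[C@H](OC(C)=O)[C@@]12C)OC(=O)[C@@H]3C | intermediate
39 | C2, C9, C14 triacetate, C8 triethylsilyl ether | CC(=O)O[C@H]1CC=C(C)[C@@H]2[C@H](OC(C)=O)[C@@]3(O[Si](CC)(CC)CC)[C@H](/C=C(/C)CC[C@H](OC(C)=O)[C@@]12C)OC(=O)[C@@H]3C | intermediate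
40 | CNP0187165.2 | CC(=O)O[C@H]1CC=C(C)[C@@H]2[C@H](OC(C)=O)[C@@]3(O)[C@H](/C=C(/C)CC[C@H](OC(C)=O)[C@@]12C)OC(=O)[C@@H]3C | target

**Step count**

Total: 26 steps. Longest linear sequence: 19 steps (steps 1–11, then 19–26); the carvone branch is 15 steps (12–26).

**Steps most likely to fail, with fallbacks**

Step 24. The allylchromium may deliver C9 to the acetate-bearing face of C10 (cis ring fusion), or the chair may place C8 axial; intermolecular allylation may also compete at practical concentration. The fallback repairs the ring fusion by known oxidation, epimerization and reduction chemistry. It sets out from 36: the cyclization is run as in step 24 and the cis-fused alcohol F1 is carried on. Dess–Martin oxidation should give the cis-fused C9 ketone F2. Its C10 hydrogen, now α to the ketone and allylic, is equilibrated with DBU in toluene to the trans-fused C9 ketone F3, which is expected to be favoured because both ring B bonds are then equatorial on ring A. Reduction with NaBH4/CeCl3·7H2O, or with LiBH(s-Bu)3 should the other face be required, comes back to the route at 38; the facial preference of this reduction would have to be established.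

Step 12. Low anti selectivity, or attack on the face syn to isopropenyl, would give the C2 epimer; the later enolization of 22 at the congested C1–H (step 14) may also be slow. The fallback sets C2 by reagent-controlled ketone reduction and C1 by alkylation of a β-diketone. It sets out from 21 at any C2 epimer ratio. Dess–Martin oxidation gives the β-diketone F4. K2CO3/MeI in acetone should C-methylate C1 anti to isopropenyl to give the methylated diketone F5. (R)-2-Methyl-CBS-oxazaborolidine with BH3·SMe2 should reduce the side-chain ketone, which is flanked by the quaternary C1 and a CH2 and is less hindered than the conjugated ring ketone, to the 2S alcohol F6. Et3SiOTf/2,6-lutidine then comes back to the route at 24.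

Step 8. The alkynyllithium may fail to add to the neopentyl lactone carbonyl, or add twice after collapse of the hemiketal. The fallback builds the ynone by reduction, Grignard addition and selective oxidation. It sets out from 11: (i-Bu)2AlH at −78 °C gives the lactol F7. CH3C≡CMgBr adds to its open hydroxy aldehyde form to give the propargylic diol F8 as a mixture of C7 epimers. MnO2 oxidizes only the propargylic alcohol and comes back to the route at 12.

**Further compounds**

F1 | step 24 | cis-fused alcohol (C9 and C10 inverted relative to 38) | CC(=O)O[C@H]1CC=C(C)[C@H]2[C@@H](O)[C@@]3(O[Si](CC)(CC)CC)[C@H](/C=C(/C)CC[C@H](OC(C)=O)[C@@]12C)OC(=O)[C@@H]3C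
F2 | step 24 | cis-fused C9 ketone | CC(=O)O[C@H]1CC=C(C)[C@H]2C(=O)[C@@]3(O[Si](CC)(CC)CC)[C@H](/C=C(/C)CC[C@H](OC(C)=O)[C@@]12C)OC(=O)[C@@H]3C
F3 | step 24 | trans-fused C9 ketone | CC(=O)O[C@H]1CC=C(C)[C@@H]2C(=O)[C@@]3(O[Si](CC)(CC)CC)[C@H](/C=C(/C)CC[C@H](OC(C)=O)[C@@]12C)OC(=O)[C@@H]3C
F4 | step 12 | β-diketone, 6-[3-(tert-butyldimethylsilyloxy)propanoyl]carvone | CC1=CC[C@H](C(C)=C)[C@@H](C(=O)CCO[Si](C)(C)C(C)(C)C)C1=O
F5 | step 12 | methylated diketone (methyl trans to isopropenyl) | CC1=CC[C@H](C(C)=C)[C@](C)(C(=O)CCO[Si](C)(C)C(C)(C)C)C1=O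
F6 | step 12 | 2S alcohol (24 without the triethylsilyl group) | CC1=CC[C@H](C(C)=C)[C@](C)([C@@H](O)CCO[Si](C)(C)C(C)(C)C)C1=O
F7 | step 8 | lactol of 11 (anomers) | OC1OC[C@H](C)[C@@]1(O[Si](CC)(CC)CC)CO[Si](CC)(CC)CC
F8 | step 8 | propargylic diol (C7 epimers) | CC#CC(O)[C@](O[Si](CC)(CC)CC)(CO[Si](CC)(CC)CC)[C@@H](C)CO
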